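**Strategy.** The ten-membered carbocycle (germacrane numbering: C4 = C(OH)Me, C5 = CHOH, C6 = CH–O-angeloyl, C7 = CH–CMe2OH, C10 = CHMe) is disconnected at C8–C9. This is its only CH2–CH2 bond that lies between two stereocentres and has no β-heteroatom. Both carbons are first tied through sulfur in an 11-membered thiacycloundecene 1,1-dioxide. That ring is assembled from neryl acetate (C6–C5=C4–C3–C2–C1–C10–C9) and a dithiodipropionate (C8, C7, C11) by syn-aldol and thiolate macrocyclisation. A Ramberg–Bäcklund reaction then joins the two like-polarised α-sulfonyl carbons with loss of SO2, contracting the 11-membered ring to the cyclodecadiene. Diimide removes the new olefin, and the Z-C4=C5 olefin inherited from nerol is cis-dihydroxylated last.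

Key step: step 12

Remark: atom labels C1–C11 follow the germacrane numbering above (C11 = carbinol carbon on C7). The ester is the angelate, (Z)-2-methylbut-2-enoate, as the SMILES specifies. The sense of induction in step 2 is assigned by analogy with geraniol; the antipodal ligand would be used if it proved opposite.

**Step 1**
Reactants: 1 neryl acetate
Product: 2 (2Z,6E)-8-hydroxy-3,7-dimethylocta-2,6-dien-1-yl acetate
Conditions: SeO2 (cat.), t-BuOOH, salicylic acid (cat.), CH2Cl2, rt
Reagents that add atoms: tert-butyl hydroperoxide CC(C)(C)OO (terminal oxidant; oxygen relayed through catalytic selenium dioxide O=[Se]=O)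
Why: Riley-type allylic oxidation (ene reaction, then [2,3]-sigmatropic shift) attacks the electron-richer 6,7-olefin at its (E)-methyl group, the 2,3-olefin being deactivated by the allylic acetate, so the (6E)-allylic alcohol needed for directed hydrogenation should result.

**Step 2**
Reactants: 2 (2Z,6E)-8-hydroxy-3,7-dimethylocta-2,6-dien-1-yl acetate
Product: 3 (2Z,7S)-8-hydroxy-3,7-dimethyloct-2-en-1-yl acetate
Conditions: H2 (30–100 atm), Ru(OAc)2[(S)-BINAP] (cat.), MeOH, rt
Reagents that add atoms: none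
Why: Hydroxyl-directed asymmetric hydrogenation (Noyori-type Ru–BINAP) should reduce only the olefin of the allylic alcohol, the Z-allylic acetate olefin having no coordinating OH, and by analogy with geraniol giving (R)-citronellol under the (S)-BINAP complex, hydrogen should add to the same olefin face relative to CH2OH, which here sets the (7S) centre (C10 of the target).

**Step 3**
Reactants: 3 (2Z,7S)-8-hydroxy-3,7-dimethyloct-2-en-1-yl acetate
Product: 4 (2Z,7S)-3,7-dimethyl-8-(tosyloxy)oct-2-en-1-yl acetate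
Conditions: TsCl, Et3N, DMAP (cat.), CH2Cl2, 0 °C
Reagents that add atoms: p-toluenesulfonyl chloride Cc1ccc(cc1)S(Cl)(=O)=O
Why: Sulfonylation of the only free hydroxyl, a primary alcohol, installs the leaving group at C9 for the later C–S ring closure.

**Step 4**
Reactants: 4 (2Z,7S)-3,7-dimethyl-8-(tosyloxy)oct-2-en-1-yl acetate
Product: 5 (2S,6Z)-8-hydroxy-2,6-dimethyloct-6-en-1-yl 4-methylbenzenesulfonate
Conditions: K2CO3 (cat.), MeOH, 0 °C
Reagents that add atoms: none
Why: Base-catalysed transesterification (Zemplén-type methanolysis) removes the acetate, while the β-branched primary tosylate should be inert to catalytic carbonate at 0 °C.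

**Step 5**
Reactants: 5 (2S,6Z)-8-hydroxy-2,6-dimethyloct-6-en-1-yl 4-methylbenzenesulfonate
Product: 6 (2S,6Z)-2,6-dimethyl-8-oxooct-6-en-1-yl 4-methylbenzenesulfonate
Conditions: activated MnO2, CH2Cl2, rt
Reagents that add atoms: none
Why: Allylic oxidation with MnO2 is neutral and specific for the allylic alcohol, so the Z geometry of the C4=C5 olefin and the tosylate should survive.

**Step 6**
Reactants: 7 3,3'-dithiodipropionic acid; 8 (4R)-4-benzyl-1,3-oxazolidin-2-one (2 equiv)
Product: 10 (4R,4'R)-3,3'-[disulfanediylbis(1-oxopropane-3,1-diyl)]bis(4-benzyl-1,3-oxazolidin-2-one), via bis(pivalic) mixed anhydride 9 (not isolated)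
Conditions: t-BuCOCl, Et3N, THF, −20 °C; then 8, LiCl, rt
Reagents that add atoms: none
Why: Mixed-anhydride N-acylation of the oxazolidinone (LiCl/Et3N activation) converts both carboxyl groups into imides without touching the disulfide, which serves as a thiol protecting group removable under neutral conditions.

**Step 7**
Reactants: 10 (4R,4'R)-3,3'-[disulfanediylbis(1-oxopropane-3,1-diyl)]bis(4-benzyl-1,3-oxazolidin-2-one); 6 (2S,6Z)-2,6-dimethyl-8-oxooct-6-en-1-yl 4-methylbenzenesulfonate (2 equiv)
Product: 12 disulfide-linked bis-syn-aldol adduct (each half: (4R)-4-benzyl-3-[(2R,3S,4Z,9S)-3-hydroxy-5,9-dimethyl-2-(sulfanylmethyl)-10-(tosyloxy)dec-4-enoyl]-1,3-oxazolidin-2-one), via bis(dibutylboron Z-enolate) 11 (not isolated)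
Conditions: Bu2BOTf, i-Pr2NEt, CH2Cl2, −78 → 0 °C; then 6, −78 → 0 °C; pH 7 buffer/MeOH work-up (no peroxide)
Reagents that add atoms: none
Why: Evans syn-aldol: each (Z)-boron enolate should react through a chair Zimmerman–Traxler transition state on the face remote from the benzyl group of the (R)-auxiliary, setting C7 and C6 as (2R,3S) in each arm, with enolisation and aldehyde addition at −78 °C to suppress β-elimination of the disulfide and Z→E isomerisation of the enal.

**Step 8**
Reactants: 12 disulfide-linked bis-syn-aldol adduct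
Product: 13 disulfide-linked bis(methyl ester) (each half: methyl (2R,3S,4Z,9S)-3-hydroxy-5,9-dimethyl-2-(sulfanylmethyl)-10-(tosyloxy)dec-4-enoate)
Conditions: NaOMe (cat.), MeOH/CH2Cl2, −15 → 0 °C
Reagents that add atoms: methanol CO
Why: Methoxide attacks the exocyclic imide carbonyl (transesterification assisted by the free β-hydroxyl), releasing the auxiliary and giving the methyl ester at low temperature, where retro-aldol and epimerisation at C7 should not compete.

**Step 9**
Reactants: 13 disulfide-linked bis(methyl ester)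
Product: 15 methyl (3R,4S,5Z,10S)-4-hydroxy-6,10-dimethyl-1-thiacycloundec-5-ene-3-carboxylate, via thiol 14 (not isolated)
Conditions: PBu3, H2O, THF, rt; then slow addition to Cs2CO3, degassed DMF (ca. 2 mM), rt
Reagents that add atoms: none
Why: Phosphine/water reduction of the disulfide gives the thiol, whose caesium thiolate should close the 11-membered thiacycle by intramolecular SN2 (11-exo-tet) on the primary tosylate under high dilution, the Z-olefin pre-bending the chain and no stereocentre being touched.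

**Step 10**
Reactants: 15 methyl (3R,4S,5Z,10S)-4-hydroxy-6,10-dimethyl-1-thiacycloundec-5-ene-3-carboxylate
Product: 17 (3R,4S,5Z,10S)-3-(2-hydroxypropan-2-yl)-6,10-dimethyl-1-thiacycloundec-5-en-4-ol, via methyl ketone 16 (not isolated)
Conditions: MeMgBr (excess), THF, 0 °C → rt
Reagents that add atoms: methylmagnesium bromide C[Mg]Br
Why: Double Grignard addition to the ester through the methyl ketone furnishes the C11 tertiary carbinol, and at the same time removes the only acidic C–H (C7–H) that could later trigger β-elimination of the sulfone.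

**Step 11**
Reactants: 17 (3R,4S,5Z,10S)-3-(2-hydroxypropan-2-yl)-6,10-dimethyl-1-thiacycloundec-5-en-4-ol
Product: 18 (3R,4S,5Z,10S)-4-hydroxy-3-(2-hydroxypropan-2-yl)-6,10-dimethyl-1-thiacycloundec-5-ene 1,1-dioxide
Conditions: potassium peroxymonosulfate (Oxone), NaHCO3, MeOH/H2O, 0 °C → rt
Reagents that add atoms: potassium peroxymonosulfate [K+].[O-]S(=O)(=O)OO
Why: Peroxymonosulfate oxidises the sulfide through the sulfoxide to the sulfone far faster than it epoxidises an isolated trisubstituted olefin without a ketone catalyst, and the bicarbonate buffer protects the allylic alcohol from acid.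

**Step 12**
Reactants: 18 (3R,4S,5Z,10S)-4-hydroxy-3-(2-hydroxypropan-2-yl)-6,10-dimethyl-1-thiacycloundec-5-ene 1,1-dioxide
Product: 21 (1S,2Z,7S,8Z,10R)-10-(2-hydroxypropan-2-yl)-3,7-dimethylcyclodeca-2,8-dien-1-ol (8E isomer may accompany it), via alpha-bromo sulfone 19 (not isolated), via episulfone 20 (not isolated)
Conditions: KOH/Al2O3, BrCF2CF2Br, t-BuOH/CH2Cl2, 0 °C → rt
Reagents that add atoms: none
Why: Ramberg–Bäcklund reaction in its in-situ-halogenating form, whose closest precedents are sulfone extrusions that turn n-membered cyclic sulfones into (n−1)-membered cycloalkenes: KOH deprotonates an α-sulfonyl CH2 (C9 or C8), the carbanion takes Br+ from BrCF2CF2Br (which collapses to C2F4 and bromide, so no dihalocarbene can attack the C4=C5 olefin), the α'-carbanion displaces bromide in a 1,3-elimination, and the resulting episulfone loses SO2 to give the C8=C9 olefin. The only ring closed is the transient thiirane dioxide (3-exo-tet); the ten-membered carbocycle arises from the eleven-membered thiacycle by excision of sulfur, a one-atom ring contraction that unites two carbons of the same (nucleophilic, α-sulfonyl) polarity. No stereocentre is created and C6, C7 and C10 are untouched, because C7–H and C10–H are not acidic and carry no β-leaving group now that C11 is a carbinol and no longer an ester. The step is convergent: either α-carbon may be brominated, either episulfone diastereomer may form, and both olefin geometries lead to the same compound after step 13, so the only selectivity required is chemoselectivity towards the two hydroxyls (present as alkoxides) and the trisubstituted olefin. The main liability, a base-accelerated [3,3] shift of the 3-oxido-1,5-diene product, should be slow in the protic, hydrogen-bonding medium at room temperature.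

**Step 13**
Reactants: 21 (1S,2Z,7S,8Z,10R)-10-(2-hydroxypropan-2-yl)-3,7-dimethylcyclodeca-2,8-dien-1-ol
Product: 22 (1S,2Z,7S,10R)-10-(2-hydroxypropan-2-yl)-3,7-dimethylcyclodec-2-en-1-ol
Conditions: 2-nitrobenzenesulfonohydrazide, Et3N, CH2Cl2, rt
Reagents that add atoms: none
Why: Diimide reduction (concerted syn transfer of H2) is much faster at the 1,2-disubstituted C8=C9 olefin than at the trisubstituted C4=C5 olefin, so both geometric isomers of 21 should converge on one cyclodecenol.

**Step 14**
Reactants: 22 (1S,2Z,7S,10R)-10-(2-hydroxypropan-2-yl)-3,7-dimethylcyclodec-2-en-1-ol; 23 angelic acid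
Product: 25 (1S,2Z,7S,10R)-10-(2-hydroxypropan-2-yl)-3,7-dimethylcyclodec-2-en-1-yl (2Z)-2-methylbut-2-enoate, via angelic 2,4,6-trichlorobenzoic mixed anhydride 24 (not isolated)
Conditions: 23, 2,4,6-trichlorobenzoyl chloride, Et3N, toluene, rt; then 22, 80 °C (no DMAP)
Reagents that add atoms: none
Why: Yamaguchi-type mixed-anhydride esterification acylates the secondary allylic C6 alcohol without nucleophilic catalyst, which avoids Z→E isomerisation to the tiglate, while the tertiary C11 hydroxyl is too hindered to react.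

**Step 15**
Reactants: 25 (1S,2Z,7S,10R)-10-(2-hydroxypropan-2-yl)-3,7-dimethylcyclodec-2-en-1-yl (2Z)-2-methylbut-2-enoate
Product: 26 (1R,2S,3R,7S,10R)-2,3-dihydroxy-10-(2-hydroxypropan-2-yl)-3,7-dimethylcyclodecyl (2Z)-2-methylbut-2-enoate (target)
Conditions: OsO4 (cat.), NMO, acetone/H2O, 0 °C → rt
Reagents that add atoms: N-methylmorpholine N-oxide C[N+]1([O-])CCOCC1; water O; osmium tetroxide O=[Os](=O)(=O)=O (catalytic oxygen carrier)
Why: Catalytic OsO4/NMO cis-dihydroxylation should take the electron-rich ring olefin in preference to the conjugated angelate olefin, syn addition to the Z-olefin fixing C4 relative to C5, and with H6 held in the olefin plane by A(1,3) strain against C3 the ring segment through C7 and its CMe2OH group shields the inner face, so osmium should add from the outer face, trans to the C6 acyloxy group, giving (4R,5S).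

**Compound list**

1 | neryl acetate, (2Z)-3,7-dimethylocta-2,6-dien-1-yl acetate | CC(C)=CCC/C(C)=C\COC(C)=O | starting material
2 | (2Z,6E)-8-hydroxy-3,7-dimethylocta-2,6-dien-1-yl acetate | OC/C(C)=C/CC/C(C)=C\COC(C)=O | intermediate
3 | (2Z,7S)-8-hydroxy-3,7-dimethyloct-2-en-1-yl acetate | OC[C@@H](C)CCC/C(C)=C\COC(C)=O | intermediate
4 | (2Z,7S)-3,7-dimethyl-8-(tosyloxy)oct-2-en-1-yl acetate | Cc1ccc(cc1)S(=O)(=O)OC[C@@H](C)CCC/C(C)=C\COC(C)=O | intermediate
5 | (2S,6Z)-8-hydroxy-2,6-dimethyloct-6-en-1-yl 4-methylbenzenesulfonate | Cc1ccc(cc1)S(=O)(=O)OC[C@@H](C)CCC/C(C)=C\CO | intermediate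
6 | (2S,6Z)-2,6-dimethyl-8-oxooct-6-en-1-yl 4-methylbenzenesulfonate | Cc1ccc(cc1)S(=O)(=O)OC[C@@H](C)CCC/C(C)=C\C=O | intermediate
7 | 3,3'-dithiodipropionic acid | OC(=O)CCSSCCC(O)=O | starting material
8 | (4R)-4-benzyl-1,3-oxazolidin-2-one | O=C1N[C@H](Cc2ccccc2)CO1 | starting material
9 | bis(pivalic) mixed anhydride of 7 | CC(C)(C)C(=O)OC(=O)CCSSCCC(=O)OC(=O)C(C)(C)C | intermediate (not isolated)
10 | (4R,4'R)-3,3'-[disulfanediylbis(1-oxopropane-3,1-diyl)]bis(4-benzyl-1,3-oxazolidin-2-one) | O=C(CCSSCCC(=O)N1[C@H](Cc2ccccc2)COC1=O)N1[C@H](Cc2ccccc2)COC1=O | intermediate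
11 | bis[(Z)-dibutylboron enolate] of 10 | CCCCB(CCCC)O/C(=C\CSSC/C=C(\OB(CCCC)CCCC)N1[C@H](Cc2ccccc2)COC1=O)N1[C@H](Cc2ccccc2)COC1=O | intermediate (not isolated)
12 | disulfide-linked bis-syn-aldol adduct; each half (4R)-4-benzyl-3-[(2R,3S,4Z,9S)-3-hydroxy-5,9-dimethyl-2-(sulfanylmethyl)-10-(tosyloxy)dec-4-enoyl]-1,3-oxazolidin-2-one | O=C(N1[C@H](Cc2ccccc2)COC1=O)[C@H](CSSC[C@@H](C(=O)N1[C@H](Cc2ccccc2)COC1=O)[C@@H](O)/C=C(C)\CCC[C@H](C)COS(=O)(=O)c1ccc(C)cc1)[C@@H](O)/C=C(C)\CCC[C@H](C)COS(=O)(=O)c1ccc(C)cc1 | intermediate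
13 | disulfide-linked bis(methyl ester); each half methyl (2R,3S,4Z,9S)-3-hydroxy-5,9-dimethyl-2-(sulfanylmethyl)-10-(tosyloxy)dec-4-enoate | COC(=O)[C@H](CSSC[C@@H](C(=O)OC)[C@@H](O)/C=C(C)\CCC[C@H](C)COS(=O)(=O)c1ccc(C)cc1)[C@@H](O)/C=C(C)\CCC[C@H](C)COS(=O)(=O)c1ccc(C)cc1 | intermediate
14 | methyl (2R,3S,4Z,9S)-3-hydroxy-5,9-dimethyl-2-(sulfanylmethyl)-10-(tosyloxy)dec-4-enoate | COC(=O)[C@H](CS)[C@@H](O)/C=C(C)\CCC[C@H](C)COS(=O)(=O)c1ccc(C)cc1 | intermediate (not isolated)
15 | methyl (3R,4S,5Z,10S)-4-hydroxy-6,10-dimethyl-1-thiacycloundec-5-ene-3-carboxylate | COC(=O)[C@@H]1CSC[C@@H](C)CCC/C(C)=C\[C@@H]1O | intermediate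
16 | 1-[(3R,4S,5Z,10S)-4-hydroxy-6,10-dimethyl-1-thiacycloundec-5-en-3-yl]ethan-1-one | CC(=O)[C@@H]1CSC[C@@H](C)CCC/C(C)=C\[C@@H]1O | intermediate (not isolated)
17 | (3R,4S,5Z,10S)-3-(2-hydroxypropan-2-yl)-6,10-dimethyl-1-thiacycloundec-5-en-4-ol | CC(C)(O)[C@@H]1CSC[C@@H](C)CCC/C(C)=C\[C@@H]1O | intermediate
18 | (3R,4S,5Z,10S)-4-hydroxy-3-(2-hydroxypropan-2-yl)-6,10-dimethyl-1-thiacycloundec-5-ene 1,1-dioxide | CC(C)(O)[C@@H]1CS(=O)(=O)C[C@@H](C)CCC/C(C)=C\[C@@H]1O | intermediate
19 | 11-bromo derivative of 18 (bromine on C9, epimers; the C8-bromo isomer would converge) | CC(C)(O)[C@@H]1CS(=O)(=O)C(Br)[C@@H](C)CCC/C(C)=C\[C@@H]1O | intermediate (not isolated)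
20 | episulfone, (4Z)-2-(2-hydroxypropan-2-yl)-5,9-dimethyl-11-thiabicyclo[8.1.0]undec-4-en-3-ol 11,11-dioxide (C1/C10 epimers) | CC(C)(O)[C@@H]1C2C(S2(=O)=O)[C@@H](C)CCC/C(C)=C\[C@@H]1O | intermediate (not isolated)
21 | (1S,2Z,7S,8Z,10R)-10-(2-hydroxypropan-2-yl)-3,7-dimethylcyclodeca-2,8-dien-1-ol | CC(C)(O)[C@@H]1/C=C\[C@@H](C)CCC/C(C)=C\[C@@H]1O | intermediate
22 | (1S,2Z,7S,10R)-10-(2-hydroxypropan-2-yl)-3,7-dimethylcyclodec-2-en-1-ol | CC(C)(O)[C@@H]1CC[C@@H](C)CCC/C(C)=C\[C@@H]1O | intermediate
23 | angelic acid, (2Z)-2-methylbut-2-enoic acid | C/C=C(/C)C(O)=O | starting material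
24 | angelic 2,4,6-trichlorobenzoic mixed anhydride | C/C=C(/C)C(=O)OC(=O)c1c(Cl)cc(Cl)cc1Cl | intermediate (not isolated)
25 | (1S,2Z,7S,10R)-10-(2-hydroxypropan-2-yl)-3,7-dimethylcyclodec-2-en-1-yl (2Z)-2-methylbut-2-enoate | CC(C)(O)[C@@H]1CC[C@@H](C)CCC/C(C)=C\[C@@H]1OC(=O)/C(C)=C\C | intermediate
26 | (1R,2S,3R,7S,10R)-2,3-dihydroxy-10-(2-hydroxypropan-2-yl)-3,7-dimethylcyclodecyl (2Z)-2-methylbut-2-enoate | C/C=C(/C)C(=O)O[C@@H]1[C@H](C(C)(C)O)CC[C@@H](C)CCC[C@@](C)(O)[C@H]1O | target

**Totals.** 15 steps in all; the longest linear sequence is 14 steps (steps 1–5 and 7–15, from neryl acetate).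

**Steps most likely to fail**

1. Step 12 (key step). As the second olefin forms, the C6 alkoxide sits in a 3-oxido-1,5-diene and may undergo base-accelerated [3,3] sigmatropic collapse of the ring; closure of the episulfone at the two β-branched α-carbons may also be sluggish. Fallback: remove the alkoxide from the substrate. Starting from 18, the C6 hydroxyl would be silylated selectively (TBSOTf, 2,6-lutidine, −78 °C) to the silyl ether sulfone F1. The same sulfone extrusion would give the silyl ether diene F2, diimide reduction the silyl ether cyclodecene F3, and Bu4NF would remove silicon, rejoining the route at 22.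

2. Step 9. Intermolecular S-alkylation (oligomerisation) may outrun closure of the strained 11-membered ring, and the β-thio ester may epimerise at C7 through reversible retro-thia-Michael elimination under base. Fallback: form the C–S bond bimolecularly and close the ring at C6–C7 instead. Starting from 10 and 5, reduction of 10 (PBu3, H2O) would give the thiol imide F4, which would be S-alkylated with tosylate 5 (Cs2CO3, DMF) to the thioether alcohol F5 and oxidised (MnO2) to the Z-enal F6. An auxiliary-controlled intramolecular titanium-enolate syn-aldol (TiCl4, i-Pr2NEt, CH2Cl2, high dilution) would give the thiacycle imide F7, and methanolysis (NaOMe, MeOH) would rejoin the route at 15.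

3. Step 15. Facial selectivity on the conformationally mobile ten-membered ring may be poor, or the angelate olefin may be oxidised competitively. Fallback: dihydroxylate before acylation under hydroxyl direction. Starting from 22, stoichiometric OsO4·TMEDA (CH2Cl2, −78 °C) would be delivered by hydrogen bonding from the face carrying the C6 hydroxyl in the A(1,3)-minimised conformer (the same face as in the main route), giving the tetraol F8. The ring-cis C4/C5 diol would be protected selectively (2,2-dimethoxypropane, PPTS) as the acetonide F9, the C6 hydroxyl esterified as in step 14 to the acetonide angelate F10, and the acetonide hydrolysed with aqueous acetic acid, arriving at 26.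

**Further compounds**

F1 | step 12 | (3R,4S,5Z,10S)-4-[(tert-butyldimethylsilyl)oxy]-3-(2-hydroxypropan-2-yl)-6,10-dimethyl-1-thiacycloundec-5-ene 1,1-dioxide | CC(C)(O)[C@@H]1CS(=O)(=O)C[C@@H](C)CCC/C(C)=C\[C@@H]1O[Si](C)(C)C(C)(C)C
F2 | step 12 | C6 tert-butyldimethylsilyl ether of diene 21 | CC(C)(O)[C@@H]1/C=C\[C@@H](C)CCC/C(C)=C\[C@@H]1O[Si](C)(C)C(C)(C)C
F3 | step 12 | C6 tert-butyldimethylsilyl ether of cyclodecenol 22 | CC(C)(O)[C@@H]1CC[C@@H](C)CCC/C(C)=C\[C@@H]1O[Si](C)(C)C(C)(C)C
F4 | step 9 | (4R)-4-benzyl-3-(3-sulfanylpropanoyl)-1,3-oxazolidin-2-one | O=C(CCS)N1[C@H](Cc2ccccc2)COC1=O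
F5 | step 9 | (4R)-4-benzyl-3-(3-{[(2S,6Z)-8-hydroxy-2,6-dimethyloct-6-en-1-yl]sulfanyl}propanoyl)-1,3-oxazolidin-2-one | O=C(CCSC[C@@H](C)CCC/C(C)=C\CO)N1[C@H](Cc2ccccc2)COC1=O
F6 | step 9 | (4R)-4-benzyl-3-(3-{[(2S,6Z)-2,6-dimethyl-8-oxooct-6-en-1-yl]sulfanyl}propanoyl)-1,3-oxazolidin-2-one | O=C(CCSC[C@@H](C)CCC/C(C)=C\C=O)N1[C@H](Cc2ccccc2)COC1=O
F7 | step 9 | (4R)-4-benzyl-3-{[(3R,4S,5Z,10S)-4-hydroxy-6,10-dimethyl-1-thiacycloundec-5-en-3-yl]carbonyl}-1,3-oxazolidin-2-one | O=C([C@@H]1CSC[C@@H](C)CCC/C(C)=C\[C@@H]1O)N1[C@H](Cc2ccccc2)COC1=O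
F8 | step 15 | (1R,2S,3R,7S,10R)-10-(2-hydroxypropan-2-yl)-3,7-dimethylcyclodecane-1,2,3-triol | O[C@@H]1[C@H](C(C)(C)O)CC[C@@H](C)CCC[C@@](C)(O)[C@H]1O
F9 | step 15 | 2,3-O-isopropylidene acetal (C4/C5 acetonide) of F8 | O[C@@H]1[C@H](C(C)(C)O)CC[C@@H](C)CCC[C@@]2(C)OC(C)(C)O[C@@H]12
F10 | step 15 | C6 angelate of acetonide F9 | C/C=C(/C)C(=O)O[C@@H]1[C@H](C(C)(C)O)CC[C@@H](C)CCC[C@@]2(C)OC(C)(C)O[C@@H]12
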